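**Retrosynthetic overview**

1. The acid comes from its methyl ester. The 1,2-dioxane (second ring) is closed by 6-exo peroxy-Michael addition of a C6 hydroperoxide to the 2E-enoate; the hydroperoxide is made in the same flask by SN2 perhydrolysis (inversion) of a C6 triflate.
2. The oxolane (first ring) is closed by perrhenate-mediated syn-oxidative cyclisation of the acyclic (10R)-10-hydroxy-2E,6E,17Z,19E,23-pentaenoate. O10 bonds to C7 and C6 is oxygenated in the same step; C10 sets C7 and the 6E geometry sets C6.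
3. The acyclic C24 chain comes from enantioselective addition of a C11–C24 trienylzinc to a C1–C10 aldehyde. This sets C10, the only reagent-controlled stereocentre.
4. The C1–C10 aldehyde comes from acrolein and 2-(2-bromoethyl)-1,3-dioxolane by Johnson–Claisen (6E) and Horner–Wadsworth–Emmons (2E) reactions. The C11–C24 bromide comes from a Z-selective Wittig reaction of a 7-bromoheptyl ylide with (2E)-hepta-2,6-dienal.

Assumption: the biosynthesis is taken to be oxidation of a 10-hydroxy-2,6-dienoic C24 polyene acid, in which O10 closes the oxolane onto C7 as C6 is oxygenated and a C6 hydroperoxide then adds 1,4 to the 2-enoyl unit; locants C1–C24 below are those of this chain (target 3R,6R,7S,10R: dioxane 3,6-trans, oxolane 2,5-trans, C6/C7 erythro).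

**Route**

Step 1
Reactants: 1 2-(2-bromoethyl)-1,3-dioxolane; 2 prop-2-enal (acrolein)
Product: 4 rac-1-(1,3-dioxolan-2-yl)pent-4-en-3-ol, via Grignard reagent 3 (not isolated)
Conditions: Mg, THF, 25–30 °C; then 2, −78 °C; aq. NH4Cl
Reagents that add atoms: none
Why: Grignard 1,2-addition of the acetal-masked homoenolate reagent (stable below 30 °C) to the aldehyde carbon of acrolein; the carbinol centre is racemic and is erased in step 2.

Step 2
Reactants: 4 rac-1-(1,3-dioxolan-2-yl)pent-4-en-3-ol
Product: 6 ethyl (4E)-7-(1,3-dioxolan-2-yl)hept-4-enoate, via ketene acetal 5 (not isolated)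
Conditions: MeC(OEt)3 (6 equiv), EtCO2H (5 mol %), 140 °C, EtOH distilled off
Reagents that add atoms: triethyl orthoacetate, CC(OCC)(OCC)OCC
Why: Johnson–Claisen rearrangement through a chair transition state with the acetal-bearing chain equatorial, which fixes the new C6=C7 alkene as E and gives C3–C10 with two different ends.

Step 3
Reactants: 6 ethyl (4E)-7-(1,3-dioxolan-2-yl)hept-4-enoate
Product: 8 methyl (2E,6E)-9-(1,3-dioxolan-2-yl)nona-2,6-dienoate, via aldehyde 7 (not isolated)
Conditions: iBu2AlH (1.05 equiv), CH2Cl2, −78 °C; then (MeO)2P(O)CH2CO2Me/NaH in THF, −78 °C → rt; aq. potassium sodium tartrate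
Reagents that add atoms: trimethyl phosphonoacetate, COC(=O)CP(=O)(OC)OC
Why: one-pot ester half-reduction and Horner–Wadsworth–Emmons olefination, in which the aluminium hemiacetal releases aldehyde 7 as the stabilised phosphonate anion consumes it and that anion gives the 2E enoate.

Step 4
Reactants: 8 methyl (2E,6E)-9-(1,3-dioxolan-2-yl)nona-2,6-dienoate
Product: 9 methyl (2E,6E)-10-oxodeca-2,6-dienoate
Conditions: 2 M HCl, THF, rt
Reagents that add atoms: water, O
Why: acid-catalysed acetal hydrolysis frees the C10 aldehyde, while the enoate and the isolated E alkene are inert to cold dilute acid.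

Step 5
Reactants: 10 1,7-dibromoheptane
Product: 11 (7-bromoheptyl)triphenylphosphonium bromide
Conditions: PPh3 (1 equiv), 10 (4 equiv), MeCN, reflux; excess 10 recovered
Reagents that add atoms: triphenylphosphine, c1ccc(cc1)P(c1ccccc1)c1ccccc1
Why: SN2 quaternisation of the phosphine (phosphonium salt formation), with the excess of dibromide suppressing the bis-phosphonium salt.

Step 6
Reactants: 12 pent-4-enal; 13 (triphenylphosphoranylidene)acetaldehyde
Product: 14 (2E)-hepta-2,6-dienal
Conditions: toluene, 80 °C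
Reagents that add atoms: none
Why: Wittig olefination with a formyl-stabilised ylide is E-selective, and a slight excess of 12 limits a second homologation.

Step 7
Reactants: 11 (7-bromoheptyl)triphenylphosphonium bromide; 14 (2E)-hepta-2,6-dienal
Product: 16 (5E,7Z)-14-bromotetradeca-1,5,7-triene, via ylide 15 (not isolated)
Conditions: NaN(SiMe3)2 (1.0 equiv), THF, −78 °C; then 14, −78 → 0 °C
Reagents that add atoms: none
Why: Z-selective Wittig olefination of a non-stabilised ylide under lithium-free conditions forms the 7Z alkene (C17=C18) beside the preformed E alkene; the primary bromide is untouched at low temperature and the minor 7E isomer is removed on AgNO3-impregnated silica.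

Step 8
Reactants: 16 (5E,7Z)-14-bromotetradeca-1,5,7-triene (3 equiv); 9 methyl (2E,6E)-10-oxodeca-2,6-dienoate (1 equiv)
Product: 19 methyl (2E,6E,10R,17Z,19E)-10-hydroxytetracosa-2,6,17,19,23-pentaenoate, via Grignard reagent 17 (not isolated), via dialkylzinc 18 (not isolated)
Conditions: Mg, Et2O; ZnCl2 (0.5 equiv per Grignard), then 1,4-dioxane, filter off MgBrCl·dioxane; Ti(OiPr)4 (1.2 equiv), (4S,5S)-TADDOL (0.2 equiv, as its Ti(OiPr)2 chelate), toluene, −25 °C; then 9; aq. NH4Cl
Reagents that add atoms: none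
Why: Seebach-type TADDOLate–titanium-catalysed enantioselective addition of a Grignard-derived, salt-free dialkylzinc to the aldehyde; the (S,S)-ligand (its enantiomer directs Si-face attack) delivers the alkyl group to the Re face and sets C10 as R, and the enoate is inert to the zinc reagent.

Step 9
Reactants: 19 methyl (2E,6E,10R,17Z,19E)-10-hydroxytetracosa-2,6,17,19,23-pentaenoate
Product: 21 methyl (2E,6S)-6-hydroxy-6-[(2S,5R)-5-[(7Z,9E)-tetradeca-7,9,13-trien-1-yl]oxolan-2-yl]hex-2-enoate, via perrhenate ester 20 (not isolated)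
Conditions: CF3CO2ReO3 (2 equiv, from Re2O7 and (CF3CO)2O in THF, evaporated), 2,6-lutidine (3 equiv), CH2Cl2, 0 °C → rt, dark; aq. NaHCO3
Reagents that add atoms: dirhenium heptoxide, O=[Re](=O)(=O)O[Re](=O)(=O)=O
Why: Kennedy-type syn-oxidative cyclisation with an acyl perrhenate of heptavalent rhenium, in which the C10 perrhenate ester adds O10 and a rhenium oxo oxygen to the same face of the 6E alkene with the C10 chain pseudo-equatorial; this gives the 2,5-trans oxolane (7S) and the threo alcohol (6S), and the diene, terminal alkene and electron-poor enoate are out of reach of the tethered oxidant.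

Step 10
Reactants: 21 methyl (2E,6S)-6-hydroxy-6-[(2S,5R)-5-[(7Z,9E)-tetradeca-7,9,13-trien-1-yl]oxolan-2-yl]hex-2-enoate
Product: 22 methyl (2E,6S)-6-[(2S,5R)-5-[(7Z,9E)-tetradeca-7,9,13-trien-1-yl]oxolan-2-yl]-6-(trifluoromethanesulfonyloxy)hex-2-enoate
Conditions: Tf2O (1.3 equiv), 2,6-lutidine (2 equiv), CH2Cl2, −78 °C; cold aq. NaHCO3, used at once
Reagents that add atoms: trifluoromethanesulfonic anhydride, O=S(=O)(OS(=O)(=O)C(F)(F)F)C(F)(F)F
Why: O-sulfonylation with retention at C6, the β-oxygen of the oxolane retarding ionisation so that the secondary triflate survives a cold work-up (as with carbohydrate triflates).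

Step 11
Reactants: 22 methyl (2E,6S)-6-[(2S,5R)-5-[(7Z,9E)-tetradeca-7,9,13-trien-1-yl]oxolan-2-yl]-6-(trifluoromethanesulfonyloxy)hex-2-enoate
Product: 24 methyl 2-[(3R,6R)-6-[(2S,5R)-5-[(7Z,9E)-tetradeca-7,9,13-trien-1-yl]oxolan-2-yl]-1,2-dioxan-3-yl]acetate, via hydroperoxide 23 (not isolated)
Conditions: H2O2 (50% aq., 30 equiv), CsOH·H2O (1.5 equiv), THF, −20 → 0 °C; then CF3CH2OH, Et2NH (0.3 equiv), rt
Reagents that add atoms: hydrogen peroxide, OO
Why: SN2 perhydrolysis of the sulfonate (Williams–Mosher type) by the weakly basic α-effect nucleophile HOO− inverts C6 to R, and the hydroperoxide then closes the ring by reversible 6-exo-trig peroxy-Michael addition to the 2E enoate, the 3,6-trans diequatorial dioxane (3R) being the thermodynamic product.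

Step 12
Reactants: 24 methyl 2-[(3R,6R)-6-[(2S,5R)-5-[(7Z,9E)-tetradeca-7,9,13-trien-1-yl]oxolan-2-yl]-1,2-dioxan-3-yl]acetate
Product: 25 2-[(3R,6R)-6-[(2S,5R)-5-[(7Z,9E)-tetradeca-7,9,13-trien-1-yl]oxolan-2-yl]-1,2-dioxan-3-yl]acetic acid (CNP0186740.6)
Conditions: LiOH·H2O (3 equiv), THF/H2O 3:1, 0 °C → rt; 1 M HCl to pH 4 at 0 °C
Reagents that add atoms: lithium hydroxide, [Li+].[OH-]
Why: saponification of the methyl ester and mild acidification, which the dialkyl peroxide, oxolane and diene tolerate in the cold and which touches no stereocentre.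

**Compound list**

1 | 2-(2-bromoethyl)-1,3-dioxolane | BrCCC1OCCO1 | starting material
2 | prop-2-enal (acrolein) | C=CC=O | starting material
3 | [2-(1,3-dioxolan-2-yl)ethyl]magnesium bromide | Br[Mg]CCC1OCCO1 | intermediate
4 | rac-1-(1,3-dioxolan-2-yl)pent-4-en-3-ol | C=CC(O)CCC1OCCO1 | intermediate
5 | 2-{3-[(1-ethoxyethenyl)oxy]pent-4-en-1-yl}-1,3-dioxolane (mixed ketene acetal) | C=CC(OC(=C)OCC)CCC1OCCO1 | intermediate
6 | ethyl (4E)-7-(1,3-dioxolan-2-yl)hept-4-enoate | CCOC(=O)CC/C=C/CCC1OCCO1 | intermediate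
7 | (4E)-7-(1,3-dioxolan-2-yl)hept-4-enal | O=CCC/C=C/CCC1OCCO1 | intermediate
8 | methyl (2E,6E)-9-(1,3-dioxolan-2-yl)nona-2,6-dienoate | COC(=O)/C=C/CC/C=C/CCC1OCCO1 | intermediate
9 | methyl (2E,6E)-10-oxodeca-2,6-dienoate | COC(=O)/C=C/CC/C=C/CCC=O | intermediate
10 | 1,7-dibromoheptane | BrCCCCCCCBr | starting material
11 | (7-bromoheptyl)triphenylphosphonium bromide | BrCCCCCCC[P+](c1ccccc1)(c1ccccc1)c1ccccc1.[Br-] | intermediate
12 | pent-4-enal | C=CCCC=O | starting material
13 | (triphenylphosphoranylidene)acetaldehyde | O=CC=P(c1ccccc1)(c1ccccc1)c1ccccc1 | starting material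
14 | (2E)-hepta-2,6-dienal | C=CCC/C=C/C=O | intermediate
15 | (7-bromoheptylidene)triphenylphosphorane | BrCCCCCCC=P(c1ccccc1)(c1ccccc1)c1ccccc1 | intermediate
16 | (5E,7Z)-14-bromotetradeca-1,5,7-triene | C=CCC/C=C/C=C\CCCCCCBr | intermediate
17 | [(7Z,9E)-tetradeca-7,9,13-trien-1-yl]magnesium bromide | C=CCC/C=C/C=C\CCCCCC[Mg]Br | intermediate
18 | bis[(7Z,9E)-tetradeca-7,9,13-trien-1-yl]zinc | C=CCC/C=C/C=C\CCCCCC[Zn]CCCCCC/C=C\C=C\CCC=C | intermediate
19 | methyl (2E,6E,10R,17Z,19E)-10-hydroxytetracosa-2,6,17,19,23-pentaenoate | C=CCC/C=C/C=C\CCCCCC[C@@H](O)CC/C=C/CC/C=C/C(=O)OC | intermediate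
20 | methyl (2E,6E,10R,17Z,19E)-10-(trioxorheniooxy)tetracosa-2,6,17,19,23-pentaenoate (alkyl perrhenate) | C=CCC/C=C/C=C\CCCCCC[C@@H](O[Re](=O)(=O)=O)CC/C=C/CC/C=C/C(=O)OC | intermediate
21 | methyl (2E,6S)-6-hydroxy-6-[(2S,5R)-5-[(7Z,9E)-tetradeca-7,9,13-trien-1-yl]oxolan-2-yl]hex-2-enoate | C=CCC/C=C/C=C\CCCCCC[C@@H]1CC[C@@H]([C@@H](O)CC/C=C/C(=O)OC)O1 | intermediate
22 | methyl (2E,6S)-6-[(2S,5R)-5-[(7Z,9E)-tetradeca-7,9,13-trien-1-yl]oxolan-2-yl]-6-(trifluoromethanesulfonyloxy)hex-2-enoate | C=CCC/C=C/C=C\CCCCCC[C@@H]1CC[C@@H]([C@@H](OS(=O)(=O)C(F)(F)F)CC/C=C/C(=O)OC)O1 | intermediate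
23 | methyl (2E,6R)-6-hydroperoxy-6-[(2S,5R)-5-[(7Z,9E)-tetradeca-7,9,13-trien-1-yl]oxolan-2-yl]hex-2-enoate | C=CCC/C=C/C=C\CCCCCC[C@@H]1CC[C@@H]([C@H](OO)CC/C=C/C(=O)OC)O1 | intermediate
24 | methyl 2-[(3R,6R)-6-[(2S,5R)-5-[(7Z,9E)-tetradeca-7,9,13-trien-1-yl]oxolan-2-yl]-1,2-dioxan-3-yl]acetate | C=CCC/C=C/C=C\CCCCCC[C@@H]1CC[C@@H]([C@H]2CC[C@H](CC(=O)OC)OO2)O1 | intermediate
25 | 2-[(3R,6R)-6-[(2S,5R)-5-[(7Z,9E)-tetradeca-7,9,13-trien-1-yl]oxolan-2-yl]-1,2-dioxan-3-yl]acetic acid | C=CCC/C=C/C=C\CCCCCC[C@@H]1CC[C@@H]([C@H]2CC[C@H](CC(=O)O)OO2)O1 | target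

**Step count and risks**

Total step count: 12. Longest linear sequence: 9 steps (steps 1, 2, 3, 4, 8, 9, 10, 11, 12, from compound 1).

The three steps most likely to fail, most risky first:

Step 11 (perhydrolysis and ring closure). The displacement takes place at a secondary carbon next to the oxolane oxygen. Possible failures are elimination, ring-oxygen participation (ring expansion to an oxane), double alkylation of H2O2, and an unfavourable cis/trans ratio at C3. The fallback sets out from 22 and replaces free H2O2 by a masked, monofunctional peroxide, so that substitution and ring closure become separate operations. Triflate 22 is treated with the known reagent 2-methoxyprop-2-yl hydroperoxide and CsOH·H2O in DMF at 0 °C. This gives the peroxyketal methyl (2E,6R)-6-[(2-methoxypropan-2-yl)peroxy]-6-[(2S,5R)-5-[(7Z,9E)-tetradeca-7,9,13-trien-1-yl]oxolan-2-yl]hex-2-enoate F1, which cannot be alkylated a second time and can be purified. Aqueous acetic acid in THF then unmasks it and the fallback comes back to the route at 23, here isolated. Compound 23 is closed to 24 with Et2NH in CF3CH2OH, where the cis dioxane can be re-equilibrated through retro-Michael and Michael addition.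

Step 9 (oxidative cyclisation on the pentaene). The acyl perrhenate or adventitious perrhenic acid may attack or isomerise the Z,E-diene, and a second cyclisation onto the enoate is conceivable. The fallback sets out from 19 and uses anti addition followed by inversion in place of syn addition. VO(acac)2 (5 mol %) and tBuOOH in CH2Cl2 epoxidise only the alkene reached from the C10 hydroxyl, giving methyl (2E,6R,7R,10R,17Z,19E)-6,7-epoxy-10-hydroxytetracosa-2,17,19,23-tetraenoate F2 (not isolated). Acetic acid then triggers 5-exo opening by O10 with inversion at C7, giving the erythro alcohol methyl (2E,6R)-6-hydroxy-6-[(2S,5R)-5-[(7Z,9E)-tetradeca-7,9,13-trien-1-yl]oxolan-2-yl]hex-2-enoate F3. The facial selectivity of this directed epoxidation is only moderate, so the 2,5-cis oxolane isomer has to be separated. Mitsunobu inversion at C6 with chloroacetic acid, PPh3 and DIAD in THF gives methyl (2E,6S)-6-(2-chloroacetoxy)-6-[(2S,5R)-5-[(7Z,9E)-tetradeca-7,9,13-trien-1-yl]oxolan-2-yl]hex-2-enoate F4. Thiourea and NaHCO3 in ethanol remove the chloroacetate under near-neutral conditions, so that no alkoxide forms next to the enoate, and the fallback comes back to the route at 21.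

Step 8 (enantioselective zinc addition). The functionalised dialkylzinc may give insufficient enantiomeric excess with this unbranched aldehyde, and it needs an excess of the chain. The fallback sets out from 9 and moves the stereo-defining event to a kinetic resolution. Corey–Chaykovsky methylenation (Me3S+ I−, NaH, DMSO/THF, 0 °C) gives the racemic oxirane methyl (2E,6E)-9-(oxiran-2-yl)nona-2,6-dienoate F5. Hydrolytic kinetic resolution with (S,S)-(salen)Co(OAc) (trivalent cobalt, 0.5 mol %; 0.55 equiv H2O), the catalyst enantiomer that hydrates the R oxirane, leaves methyl (2E,6E)-9-[(2S)-oxiran-2-yl]nona-2,6-dienoate F6. A chain one carbon shorter is made as in steps 5 and 7 from 1,6-dibromohexane, through (6-bromohexyl)triphenylphosphonium bromide F7 and its ylide (6-bromohexylidene)triphenylphosphorane F8 (not isolated), to (5E,7Z)-13-bromotrideca-1,5,7-triene F9. Its Grignard reagent [(6Z,8E)-trideca-6,8,12-trien-1-yl]magnesium bromide F10 (not isolated), with CuI (10 mol %) in THF at −40 °C, opens F6 at the CH2 terminus. The oxirane oxygen becomes O10 and the fallback comes back to the route at 19.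

Further compounds

F1 | step 11 | methyl (2E,6R)-6-[(2-methoxypropan-2-yl)peroxy]-6-[(2S,5R)-5-[(7Z,9E)-tetradeca-7,9,13-trien-1-yl]oxolan-2-yl]hex-2-enoate | C=CCC/C=C/C=C\CCCCCC[C@@H]1CC[C@@H]([C@H](OOC(C)(C)OC)CC/C=C/C(=O)OC)O1
F2 | step 9 | methyl (2E,6R,7R,10R,17Z,19E)-6,7-epoxy-10-hydroxytetracosa-2,17,19,23-tetraenoate | C=CCC/C=C/C=C\CCCCCC[C@@H](O)CC[C@H]1O[C@@H]1CC/C=C/C(=O)OC
F3 | step 9 | methyl (2E,6R)-6-hydroxy-6-[(2S,5R)-5-[(7Z,9E)-tetradeca-7,9,13-trien-1-yl]oxolan-2-yl]hex-2-enoate | C=CCC/C=C/C=C\CCCCCC[C@@H]1CC[C@@H]([C@H](O)CC/C=C/C(=O)OC)O1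
F4 | step 9 | methyl (2E,6S)-6-(2-chloroacetoxy)-6-[(2S,5R)-5-[(7Z,9E)-tetradeca-7,9,13-trien-1-yl]oxolan-2-yl]hex-2-enoate | C=CCC/C=C/C=C\CCCCCC[C@@H]1CC[C@@H]([C@@H](OC(=O)CCl)CC/C=C/C(=O)OC)O1
F5 | step 8 | methyl (2E,6E)-9-(oxiran-2-yl)nona-2,6-dienoate (racemic) | COC(=O)/C=C/CC/C=C/CCC1CO1
F6 | step 8 | methyl (2E,6E)-9-[(2S)-oxiran-2-yl]nona-2,6-dienoate | COC(=O)/C=C/CC/C=C/CC[C@H]1CO1
F7 | step 8 | (6-bromohexyl)triphenylphosphonium bromide | BrCCCCCC[P+](c1ccccc1)(c1ccccc1)c1ccccc1.[Br-]
F8 | step 8 | (6-bromohexylidene)triphenylphosphorane | BrCCCCCC=P(c1ccccc1)(c1ccccc1)c1ccccc1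
F9 | step 8 | (5E,7Z)-13-bromotrideca-1,5,7-triene | C=CCC/C=C/C=C\CCCCCBr
F10 | step 8 | [(6Z,8E)-trideca-6,8,12-trien-1-yl]magnesium bromide | C=CCC/C=C/C=C\CCCCC[Mg]Br
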